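The flasks gamma, epsilon, autumn and winter each carry 9.4 mol% of initiator on the free monomer charged, and a closed flask keeps that ratio of charges. So we count turnovers. The runs show no chains, so this link is a guess: we take one chain begun per initiator charged and none from the transfer agent, which makes initiator the limiting reagent for chains. The average length is then the share of the charge in chains times the charge ratio, free monomer charged over initiator charged, 10.6.

| flask | free monomer | transfer agent | initiator | remark | time |
|---|---|---|---|---|---|
| gamma | 0.26 M | 0.062 M | 9.4 mol% | run made earlier |  |
| epsilon | 0.93 M | 0.062 M | 9.4 mol% | run made earlier |  |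
| autumn | 0.62 M | 0.0620 M | 9.4 mol% |  | 15 h |
| winter | 0.20 M | 0.0620 M | 9.4 mol% |  | 15 h |

| run | time / h | monomer in chains / % | free monomer / % |
|---|---|---|---|
| gamma | 0.833 | 1.1 | 97.8 |
| gamma | 1.33 | 3.6 | 95.8 |
| gamma | 2.50 | 6.3 | 92.4 |
| gamma | 4.00 | 9.4 | 89.7 |
| gamma | 6.00 | 13.5 | 84.5 |
| gamma | 10.0 | 19.1 | 77.9 |
| epsilon | 0.833 | 8.4 | 91.1 |
| epsilon | 1.33 | 11.5 | 88.2 |
| epsilon | 2.50 | 18.0 | 79.5 |
| epsilon | 4.00 | 24.7 | 71.2 |
| epsilon | 6.00 | 31.4 | 64.0 |
| epsilon | 10.0 | 37.0 | 56.0 |

(each reading ± 0.5 percentage points)

- the average divides the monomer in chains by the number of chains begun, living and dead together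
- the earlier runs do not show the number of chains; that part of a forecast is a guess

- which of the two ends with the longer chains by the average number of monomer units in a chain (chains begun, living or dead) ("neither" if they lie within 10%) (autumn / winter / neither)
- average number of monomer units in a chain (chains begun, living or dead) at the end, autumn
- average number of monomer units in a chain (chains begun, living or dead) at the end, winter

What remains is the share in chains at 15 h. At 10.0 h gamma holds 19.1% and epsilon 37.0%, so the share goes with the charge to the power 0.519. That puts autumn at 30.0% and winter at 16.7% at that time. Gamma gained 5.6 percentage points from 6.00 h to 10.0 h, and epsilon 5.6 points. Holding that pace adds 7 points by 15 h, which gives 3.93 for autumn and 2.52 for winter.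

The weak link is that held pace. Gamma's gain per hour in its last interval is 0.683 of that in the interval before. With this factor the added share is 4.8 points, and we commit to 3.70 for autumn and 2.28 for winter. Autumn is longer by the factor 1.62.

The forecast, made apart from this reckoning, gave 3 for autumn and 1.7 for winter, with autumn longer, and said “The chain count is the guess”.

The flask gives 3.96 for autumn and 2.35 for winter, so autumn ends longer.

    living end + free monomer → dead end (k = 0.216 L mol⁻¹ h⁻¹)
    free monomer + living end → monomer in chains + living end, rate k2*[living end]*[free monomer] (k = 0.984 L mol⁻¹ h⁻¹)
    free monomer + initiator → living end + monomer in chains (k = 1.12 L mol⁻¹ h⁻¹)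
    living end + transfer agent → dead chain (kL = 0.288 L mol⁻¹ h⁻¹)

Each chain is begun by one initiator, and the transfer agent begins none: it only turns a living end into a dead chain. Winter ends shorter because of its thinner charge of free monomer: with that difference taken away, so that winter is run at autumn's charge, it gives 3.96 in place of 2.35. Autumn's 37.2% in chains times the ratio makes 3.96, and winter's 20.9%, with 5.4% of its initiator left, makes 2.35. The neighbour flask, autumn's recipe at 0.25 M of free monomer, holds 24.0% in chains with 2.9% of its initiator left, so the ratio gives 2.63, and that flask gives 2.63.

The earlier runs and the new flask were generated by integration on assumed constants; noise was put on by code.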